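The route cuts the C1–C2 bond of ring B. C1 is doubly benzylic. It sits on C8a of ring A, whose C8 and C6 methoxy groups are ortho and para donors, and on the 3,4-dimethoxyphenyl ring with its para donor, so it can be a stabilised diarylmethyl cation. C2 carries its CH2OH carbon at the aldehyde level and can therefore act as an enamine carbon. A chiral imidazolidinone salt with In(OTf)3 joins the two, closing ring B and setting C1 and C2 in one operation. The precursor is a methyl (E)-2-benzylidene-4-oxobutanoate whose ring A bears, ortho to the alkene, a racemic diarylmethyl methyl ether as the latent cation.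

Key step: step 7

**Remarks before the route**

- **Numbering:** C1 (aryl-bearing), C2, C3, C4, C4a, C5–C8, C8a. Ring A is the aromatic ring of the bicycle, ring B the dihydro ring, and ring C the pendant 3,4-dimethoxyphenyl group.
- **Descriptors re-derived from the target:**
  - At C1 the order is C8a > ring C > C2 > H, which gives R.
  - At C2 the order is CH2OH (or CHO) > C3 > C1 > H, which gives S.
  - The two substituents are trans.
  - In the precursor the alkene is E, with ring A trans to CO2Me and therefore cis to the CH2CHO arm.
- **Donors:** ring A offers an ortho (C8) and a para (C6) donor to C1. Ring C offers only its para methoxy group, because its other methoxy group is meta.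
- **Carbinol oxygen as a methyl ether (from step 3 on):**
  - A free benzhydrol ortho to a formyl group would close to a lactol and dehydrate to an isobenzofuran.
  - Its alkoxide would add to the acrylate in a five-membered oxa-Michael closure under the olefination base.
  - The methyl ether ionises to the same cation, so nothing is lost in the key step.
- **Aldehyde masked as an allyl group:**
  - It is released under near-neutral oxidative conditions.
  - An acetal would need acid that also ionises the diarylmethyl ether, and an achiral enol ether could then close ring B without the catalyst.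
- **Assumption:** the sense of induction follows the accepted shielding model of the cis-(2S,5S) imidazolidinone. If the tethered cation shows the opposite sense, the equally available (2R,5R) enantiomer is used.

**Route**

Step 1
Reactants: 1 2-bromo-3,4,5-trimethoxybenzaldehyde
Product: 2 2-bromo-1-(dimethoxymethyl)-3,4,5-trimethoxybenzene
Conditions: HC(OMe)3, p-TsOH·H2O (cat.), MeOH, reflux; Et3N quench
Reagents that add atoms: trimethyl orthoformate, COC(OC)OC; methanol, CO
Why: Acid-catalysed acetalisation, driven by the orthoformate as water scavenger, masks the aldehyde against n-BuLi, and the dimethyl acetal is chosen because it later hydrolyses far faster than the diarylmethyl ether ionises.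

Step 2
Reactants: 2 2-bromo-1-(dimethoxymethyl)-3,4,5-trimethoxybenzene; 3 veratraldehyde (3,4-dimethoxybenzaldehyde)
Product: 5 (3,4-dimethoxyphenyl)[6-(dimethoxymethyl)-2,3,4-trimethoxyphenyl]methanol (racemic), via aryllithium 4 (not isolated)
Conditions: n-BuLi, THF, −78 °C; then 3, −78 → 0 °C; H2O quench; Et3N-washed silica
Reagents that add atoms: none
Why: Bromine–lithium exchange outruns any attack on the acetal, the aryllithium is held by the flanking methoxy and acetal oxygens, and its 1,2-addition to the aldehyde gives the carbinol as a racemate, which does not matter because this centre is erased in step 7.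

Step 3
Reactants: 5 (3,4-dimethoxyphenyl)[6-(dimethoxymethyl)-2,3,4-trimethoxyphenyl]methanol
Product: 7 2-[(3,4-dimethoxyphenyl)(methoxy)methyl]-3,4,5-trimethoxybenzaldehyde (racemic), via methyl ether acetal 6 (not isolated)
Conditions: NaH, MeI, THF–DMF, 0 °C → rt; then H2O, AcOH to pH 3–4, rt, short contact
Reagents that add atoms: iodomethane, CI; water, O
Why: Williamson etherification of the sodium alkoxide caps the oxygen before the aldehyde is freed, and the following specific-acid hydrolysis of the electron-rich aryl dimethyl acetal is orders of magnitude faster at this pH than ionisation of the diarylmethyl ether, so neither lactol nor isobenzofuran formation can set in.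

Step 4
Reactants: 8 trimethyl phosphonoacetate; 9 allyl bromide
Product: 10 methyl 2-(dimethoxyphosphoryl)pent-4-enoate (racemic)
Conditions: NaH, THF, 0 °C; then 9, 0 °C → rt; distillation
Reagents that add atoms: none
Why: SN2 C-alkylation of the stabilised phosphonoacetate anion with a reactive allylic halide is routine, a slight excess of 8 limits double alkylation, and the product can be purified by distillation.

Step 5
Reactants: 7 2-[(3,4-dimethoxyphenyl)(methoxy)methyl]-3,4,5-trimethoxybenzaldehyde; 10 methyl 2-(dimethoxyphosphoryl)pent-4-enoate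
Product: 11 methyl (E)-2-[2-[(3,4-dimethoxyphenyl)(methoxy)methyl]-3,4,5-trimethoxybenzylidene]pent-4-enoate
Conditions: 10, NaH, THF, 0 °C; then 7, 0 °C → rt
Reagents that add atoms: none
Why: In the Horner–Wadsworth–Emmons olefination the reversible addition of the branched phosphonate anion to an aromatic aldehyde drains through the less crowded oxaphosphetane to the (E)-alkene (ring A trans to CO2Me, cis to the allyl arm), and the minor geometric isomer is removed by chromatography.

Step 6
Reactants: 11 methyl (E)-2-[2-[(3,4-dimethoxyphenyl)(methoxy)methyl]-3,4,5-trimethoxybenzylidene]pent-4-enoate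
Product: 13 methyl (E)-2-[2-[(3,4-dimethoxyphenyl)(methoxy)methyl]-3,4,5-trimethoxybenzylidene]-4-oxobutanoate, via diol 12 (not isolated)
Conditions: OsO4 (2 mol %), NaIO4 (4 equiv), 2,6-lutidine (2 equiv), 1,4-dioxane–H2O (3:1), rt; used at once
Reagents that add atoms: osmium tetroxide, O=[Os](=O)(=O)=O; sodium periodate, [Na+].[O-]I(=O)(=O)=O
Why: In the Lemieux–Johnson oxidation OsO4 attacks the unhindered monosubstituted alkene far faster than the trisubstituted, ester-deactivated and ortho-shielded one, periodate cleaves the diol in the flask, and 2,6-lutidine keeps the medium near neutral so that the diarylmethyl ether and the position of the remaining double bond are not disturbed.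

Step 7
Reactants: 13 methyl (E)-2-[2-[(3,4-dimethoxyphenyl)(methoxy)methyl]-3,4,5-trimethoxybenzylidene]-4-oxobutanoate
Product: 15 methyl (1R,2S)-1-(3,4-dimethoxyphenyl)-2-(hydroxymethyl)-6,7,8-trimethoxy-1,2-dihydronaphthalene-3-carboxylate, via cyclised aldehyde 14 (not isolated)
Conditions: (2S,5S)-5-benzyl-2-tert-butyl-3-methylimidazolidin-4-one·CF3CO2H (20 mol %), In(OTf)3 (20 mol %, added last), CH2Cl2 (0.02 M), −20 → 0 °C; then MeOH, NaBH4, −20 °C
Reagents that add atoms: none
Why: The amine salt condenses with the aldehyde of 13 to an (E)-dienamine while In(OTf)3, helped by the CF3CO2H of the salt, reversibly removes methanol from the diarylmethyl ether; the enamine carbon C2 captures the cationic C1, the iminium ion is hydrolysed to 14 by the water set free in the condensation, and NaBH4 secures the epimerisable C2 centre before isolation. The closest known reaction type is the imidazolidinone-catalysed SN1-type α-alkylation of aldehydes, dienamine-forming ones included, with diarylmethanols under Brønsted acid or In(OTf)3 co-catalysis, applied here to a substrate that holds both partners, and Lewis-acid ionisation of diarylmethyl methyl ethers for stereoselective enolate alkylation is equally established. Ring B closes in a six-membered mode in which the enamine C=C stays outside the new ring (enamine-exo) and the acceptor is a planar cation that imposes no trajectory limit. C2 is set by the catalyst: the enamine turns away from the tert-butyl group, the benzyl and tert-butyl groups cover its Re face, and C1 arrives on the Si face, which corresponds to 2S. C1 is set by the substrate: in the half-chair transition state ring C takes the pseudoaxial position away from the C8 methoxy group and anti to the exocyclic iminium carbon on C2, which gives the trans (1R,2S) relationship. The step needs α- over γ-attack, C- over N-alkylation and ring closure over intermolecular arylation: γ-attack would build a four-membered ring, the (E)-alkene holds ring A next to the CH2CHO arm, the C3 ester deactivates the alkene against indene-forming attack on the cation, N-alkylation is reversible under acid, any drift of the double bond towards the aldehyde returns through the same dienamine, and high dilution suppresses intermolecular capture.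

Step 8
Reactants: 15 methyl (1R,2S)-1-(3,4-dimethoxyphenyl)-2-(hydroxymethyl)-6,7,8-trimethoxy-1,2-dihydronaphthalene-3-carboxylate
Product: 16 [(1R,2S)-1-(3,4-dimethoxyphenyl)-6,7,8-trimethoxy-1,2-dihydronaphthalene-2,3-diyl]dimethanol (target)
Conditions: i-Bu2AlH (5 equiv), CH2Cl2, −78 → 0 °C; aq. potassium sodium tartrate
Reagents that add atoms: none
Why: Hydride reduction of the conjugated ester with i-Bu2AlH proceeds by 1,2-delivery only, leaves the C3=C4 double bond and both stereocentres (neither is acidic any longer) untouched, and any material that has lactonised through the C2 hydroxymethyl group converges on the same diol.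

**Compound list**

| No. | Name | SMILES | Role |
|---|---|---|---|
| 1 | 2-bromo-3,4,5-trimethoxybenzaldehyde | COc1cc(C=O)c(Br)c(OC)c1OC | starting material |
| 2 | 2-bromo-1-(dimethoxymethyl)-3,4,5-trimethoxybenzene | COC(OC)c1cc(OC)c(OC)c(OC)c1Br | intermediate |
| 3 | veratraldehyde | COc1ccc(C=O)cc1OC | starting material |
| 4 | [6-(dimethoxymethyl)-2,3,4-trimethoxyphenyl]lithium | [Li]c1c(C(OC)OC)cc(OC)c(OC)c1OC | intermediate |
| 5 | (3,4-dimethoxyphenyl)[6-(dimethoxymethyl)-2,3,4-trimethoxyphenyl]methanol, racemic | COc1ccc(C(O)c2c(C(OC)OC)cc(OC)c(OC)c2OC)cc1OC | intermediate |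
| 6 | methyl ether of 5, racemic | COc1ccc(C(OC)c2c(C(OC)OC)cc(OC)c(OC)c2OC)cc1OC | intermediate |
| 7 | 2-[(3,4-dimethoxyphenyl)(methoxy)methyl]-3,4,5-trimethoxybenzaldehyde, racemic | COc1ccc(C(OC)c2c(C=O)cc(OC)c(OC)c2OC)cc1OC | intermediate |
| 8 | trimethyl phosphonoacetate | COC(=O)CP(=O)(OC)OC | starting material |
| 9 | allyl bromide | C=CCBr | starting material |
| 10 | methyl 2-(dimethoxyphosphoryl)pent-4-enoate, racemic | C=CCC(C(=O)OC)P(=O)(OC)OC | intermediate |
| 11 | methyl (E)-2-[2-[(3,4-dimethoxyphenyl)(methoxy)methyl]-3,4,5-trimethoxybenzylidene]pent-4-enoate, racemic at the ether carbon | COc1ccc(C(OC)c2c(/C=C(/C(=O)OC)CC=C)cc(OC)c(OC)c2OC)cc1OC | intermediate |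
| 12 | methyl (E)-2-[2-[(3,4-dimethoxyphenyl)(methoxy)methyl]-3,4,5-trimethoxybenzylidene]-4,5-dihydroxypentanoate, diastereomer mixture | COc1ccc(C(OC)c2c(/C=C(/C(=O)OC)CC(O)CO)cc(OC)c(OC)c2OC)cc1OC | intermediate |
| 13 | methyl (E)-2-[2-[(3,4-dimethoxyphenyl)(methoxy)methyl]-3,4,5-trimethoxybenzylidene]-4-oxobutanoate, racemic at the ether carbon | COc1ccc(C(OC)c2c(/C=C(/C(=O)OC)CC=O)cc(OC)c(OC)c2OC)cc1OC | intermediate |
| 14 | methyl (1R,2S)-1-(3,4-dimethoxyphenyl)-2-formyl-6,7,8-trimethoxy-1,2-dihydronaphthalene-3-carboxylate | COc1ccc([C@@H]2c3c(cc(OC)c(OC)c3OC)C=C(C(=O)OC)[C@H]2C=O)cc1OC | intermediate |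
| 15 | methyl (1R,2S)-1-(3,4-dimethoxyphenyl)-2-(hydroxymethyl)-6,7,8-trimethoxy-1,2-dihydronaphthalene-3-carboxylate | COc1ccc([C@@H]2c3c(cc(OC)c(OC)c3OC)C=C(C(=O)OC)[C@H]2CO)cc1OC | intermediate |
| 16 | [(1R,2S)-1-(3,4-dimethoxyphenyl)-6,7,8-trimethoxy-1,2-dihydronaphthalene-2,3-diyl]dimethanol | COc1ccc([C@@H]2c3c(cc(OC)c(OC)c3OC)C=C(CO)[C@H]2CO)cc1OC | target |

**Count**

- Total steps: 8.
- Longest linear sequence: 7 (steps 1, 2, 3, 5, 6, 7, 8).

**Steps most likely to fail**

**Step 7.**
- Ring closure may run in part through the achiral dienol under Lewis acid, without the catalyst.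
- Turnover may stall through alkylation of the catalyst nitrogen.
- Facial shielding may be incomplete for a tethered cation.
- C2 may epimerise before the reduction.

The fallback gives up catalyst control for a silyl enol ether closure followed by resolution. It sets out from 13 and comes back at 16. Treatment of 13 with TBSOTf and Et3N in CH2Cl2 gives the silyl dienol ether F1. Catalytic Me3SiOTf in CH2Cl2 at −78 °C ionises the methyl ether, and the enol ether carbon closes ring B in a Mukaiyama-type SN1 alkylation to the racemic trans aldehyde F2. NaBH4 in MeOH reduces this to the racemic trans hydroxy ester F3. Steglich esterification with (S)-2-methoxy-2-phenylacetic acid gives the (1R,2S) ester F4 and the (1S,2R) ester F5, which are separated by chromatography or crystallisation. F4 is treated with i-Bu2AlH as in step 8, which cleaves both ester groups and gives 16.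

**Step 6.**
- The oxidant may also attack the trisubstituted alkene.
- The enolisable aldehyde may be over-oxidised.
- The β,γ-unsaturated aldehyde may be lost through double-bond drift or on silica during aqueous work-up.

The fallback uses no alkene cleavage and no oxidant. It sets out from 7, comes back at 13, and makes steps 4 and 5 unnecessary. Stobbe condensation of 7 with dimethyl succinate (t-BuOK, t-BuOH) gives the (E)-half-ester F6. EtSH, EDC and DMAP turn its free acid into the S-ethyl thioester F7. Fukuyama reduction (Et3SiH, Pd/C, acetone, rt) delivers 13 without passing through the lactonisation-prone alcohol level.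

**Step 5.**
- Addition of the branched phosphonate anion to the ortho-encumbered, electron-rich aldehyde may be sluggish.
- The E/Z preference may erode.

The fallback separates bond formation from the setting of geometry. It sets out from 7 and comes back at 11. The lithium enolate of methyl pent-4-enoate (LiN(i-Pr)2, THF, −78 °C) adds to 7 to give the aldol F8 as a diastereomer mixture. Ac2O, Et3N and DMAP give the acetate F9. DBU in warm toluene then eliminates it by the E1cB path to the thermodynamically preferred (E)-alkene 11.

**Further compounds**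

F1 | step 7 | methyl (2E)-4-[(tert-butyldimethylsilyl)oxy]-2-[2-[(3,4-dimethoxyphenyl)(methoxy)methyl]-3,4,5-trimethoxybenzylidene]but-3-enoate (enol ether geometry mixed) | COc1ccc(C(OC)c2c(/C=C(/C(=O)OC)C=CO[Si](C)(C)C(C)(C)C)cc(OC)c(OC)c2OC)cc1OC
F2 | step 7 | racemic trans methyl 1-(3,4-dimethoxyphenyl)-2-formyl-6,7,8-trimethoxy-1,2-dihydronaphthalene-3-carboxylate | COc1ccc([C@@H]2c3c(cc(OC)c(OC)c3OC)C=C(C(=O)OC)[C@H]2C=O)cc1OC.COc1ccc([C@H]2c3c(cc(OC)c(OC)c3OC)C=C(C(=O)OC)[C@@H]2C=O)cc1OC
F3 | step 7 | racemic trans methyl 1-(3,4-dimethoxyphenyl)-2-(hydroxymethyl)-6,7,8-trimethoxy-1,2-dihydronaphthalene-3-carboxylate | COc1ccc([C@@H]2c3c(cc(OC)c(OC)c3OC)C=C(C(=O)OC)[C@H]2CO)cc1OC.COc1ccc([C@H]2c3c(cc(OC)c(OC)c3OC)C=C(C(=O)OC)[C@@H]2CO)cc1OC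
F4 | step 7 | (S)-2-methoxy-2-phenylacetate of the (1R,2S) hydroxy ester | COc1ccc([C@@H]2c3c(cc(OC)c(OC)c3OC)C=C(C(=O)OC)[C@H]2COC(=O)[C@@H](OC)c2ccccc2)cc1OC
F5 | step 7 | (S)-2-methoxy-2-phenylacetate of the (1S,2R) hydroxy ester | COc1ccc([C@H]2c3c(cc(OC)c(OC)c3OC)C=C(C(=O)OC)[C@@H]2COC(=O)[C@@H](OC)c2ccccc2)cc1OC
F6 | step 6 | (E)-4-[2-[(3,4-dimethoxyphenyl)(methoxy)methyl]-3,4,5-trimethoxyphenyl]-3-(methoxycarbonyl)but-3-enoic acid | COc1ccc(C(OC)c2c(/C=C(/C(=O)OC)CC(=O)O)cc(OC)c(OC)c2OC)cc1OC
F7 | step 6 | methyl (E)-2-[2-[(3,4-dimethoxyphenyl)(methoxy)methyl]-3,4,5-trimethoxybenzylidene]-4-(ethylsulfanyl)-4-oxobutanoate | COc1ccc(C(OC)c2c(/C=C(/C(=O)OC)CC(=O)SCC)cc(OC)c(OC)c2OC)cc1OC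
F8 | step 5 | methyl 2-[[2-[(3,4-dimethoxyphenyl)(methoxy)methyl]-3,4,5-trimethoxyphenyl](hydroxy)methyl]pent-4-enoate (diastereomer mixture) | COc1ccc(C(OC)c2c(C(O)C(CC=C)C(=O)OC)cc(OC)c(OC)c2OC)cc1OC
F9 | step 5 | methyl 2-[acetoxy[2-[(3,4-dimethoxyphenyl)(methoxy)methyl]-3,4,5-trimethoxyphenyl]methyl]pent-4-enoate (diastereomer mixture) | COc1ccc(C(OC)c2c(C(OC(C)=O)C(CC=C)C(=O)OC)cc(OC)c(OC)c2OC)cc1OC
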